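**Retrosynthetic overview** (chromene numbering: O1, C2, C3, C4, C4a, C5–C8, C8a)
1. Last disconnection: the gem-diprenyl carbon C8 is opened by dearomative double C-prenylation, leading back to aromatic 6-benzoyl-5,7-dihydroxy-2,2-dimethyl-2H-chromene (the carbocycle is a phloroglucinol at the aromatic oxidation level).
2. Key disconnection: the whole 2H-pyran ring is split into three components, an aryne (C4a≡C8a), DMF (O1 and C4) and 2-methylprop-1-enylboronic acid (C3, C2 and both methyls). One operation makes O1–C8a, C4a–C4, C4–C3 (which ends as the C3=C4 double bond) and O1–C2.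
3. Enabling feature: the C4a=C8a bond shared by the pyran ring and the six-membered carbocycle is an aryne triple bond at the aromatic oxidation level. The oxygen on C5 next to C4a (carried as OMe) polarises it so that O1 goes to C8a, and the O1–C2 bond is the oxa-6π closure of the dienone O1=C8a–C4a=C4–C3=C2.
4. The aryne precursor, an ortho-silylaryl triflate that already carries the benzoyl group, comes from 3,5-dimethoxyphenol by ortho-bromination, retro-Brook silyl shift, lithiation between the two methoxy groups with benzoylation, and triflation.
5. Ring order: benzene carbocycle (present from the start), then the pyran ring (step 6), then dearomatisation of the carbocycle at C8 (step 8).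

Key step: step 6

Assumption: the target is an enolised β-triketone and is taken as the tautomer drawn; it has no stereocentre, so no stereocontrol is needed.

**Step 1**
Reactants: 1 3,5-dimethoxyphenol; 2 N-bromosuccinimide
Product: 3 2-bromo-3,5-dimethoxyphenol
Conditions: NBS (1.0 equiv), CH2Cl2, −78 °C to rt
Reagents that add atoms: N-bromosuccinimide (2), O=C1CCC(=O)N1Br
Why: Electrophilic aromatic bromination should go ortho to the hydroxyl and para to a methoxy group, at the position less hindered than the one between the two methoxy groups, and one equivalent at low temperature should limit dibromination.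

**Step 2**
Reactants: 3 2-bromo-3,5-dimethoxyphenol; 4 hexamethyldisilazane; 5 triisopropylsilyl trifluoromethanesulfonate
Product: 8 [3,5-dimethoxy-2-(trimethylsilyl)phenoxy]triisopropylsilane, via aryl trimethylsilyl ether 6 (not isolated), via lithium phenolate 7 (not isolated)
Conditions: HMDS, THF, 70 °C, evaporate; n-BuLi, THF, −78 °C; TIPSOTf, −78 °C to rt
Reagents that add atoms: hexamethyldisilazane (4), C[Si](C)(C)N[Si](C)(C)C; triisopropylsilyl trifluoromethanesulfonate (5), CC(C)[Si](OS(=O)(=O)C(F)(F)F)(C(C)C)C(C)C
Why: O-silylation, bromine–lithium exchange and anionic 1,3 O-to-C silyl shift (retro-Brook rearrangement) should place the trimethylsilyl group exactly where bromine sat, and the freed phenolate is then capped as a bulky, non-directing TIPS ether.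

**Step 3**
Reactants: 8 [3,5-dimethoxy-2-(trimethylsilyl)phenoxy]triisopropylsilane; 9 N-methoxy-N-methylbenzamide
Product: 11 [2,6-dimethoxy-4-(triisopropylsilyloxy)-3-(trimethylsilyl)phenyl](phenyl)methanone, via aryllithium 10 (not isolated)
Conditions: n-BuLi, TMEDA, THF, 0 °C; then 9, −78 °C to rt; then H2O
Reagents that add atoms: N-methoxy-N-methylbenzamide (9), CON(C)C(=O)c1ccccc1
Why: Directed ortho-metalation should take place only at the C–H flanked by two coordinating methoxy groups (the other C–H is shielded by the non-coordinating OTIPS group), and Weinreb ketone synthesis should stop at the ketone because the chelated tetrahedral adduct survives until the quench.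

**Step 4**
Reactants: 11 [2,6-dimethoxy-4-(triisopropylsilyloxy)-3-(trimethylsilyl)phenyl](phenyl)methanone
Product: 12 [4-hydroxy-2,6-dimethoxy-3-(trimethylsilyl)phenyl](phenyl)methanone
Conditions: TBAF (1.1 equiv), AcOH, THF, 0 °C
Reagents that add atoms: none
Why: Fluoride-mediated O-desilylation should be much faster than attack at the unactivated aryl C–SiMe3 bond, because the leaving group is a para-acyl phenoxide, and acetic acid buffers the medium.

**Step 5**
Reactants: 12 [4-hydroxy-2,6-dimethoxy-3-(trimethylsilyl)phenyl](phenyl)methanone; 13 trifluoromethanesulfonic anhydride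
Product: 14 4-benzoyl-3,5-dimethoxy-2-(trimethylsilyl)phenyl trifluoromethanesulfonate
Conditions: Tf2O, pyridine, CH2Cl2, 0 °C
Reagents that add atoms: trifluoromethanesulfonic anhydride (13), O=S(=O)(OS(=O)(=O)C(F)(F)F)C(F)(F)F
Why: O-sulfonylation of the phenol should give the ortho-silylaryl triflate aryne precursor, with the ketone, ethers and aryl silane inert under these conditions.

**Step 6**
Reactants: 14 4-benzoyl-3,5-dimethoxy-2-(trimethylsilyl)phenyl trifluoromethanesulfonate; 15 N,N-dimethylformamide (reagent and solvent); 16 (2-methylprop-1-en-1-yl)boronic acid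
Product: 21 (5,7-dimethoxy-2,2-dimethyl-2H-chromen-6-yl)(phenyl)methanone, via aryne 17 (not isolated), via aminomethylene dienone 18 (not isolated), via allylic amine 19 (not isolated), via vinyl quinone methide 20 (not isolated)
Conditions: CsF (3 equiv), 16 (2 equiv), DMF, 25 °C (slow addition of 14); then 90 °C
Reagents that add atoms: N,N-dimethylformamide (15), CN(C)C=O; (2-methylprop-1-en-1-yl)boronic acid (16), CC(C)=CB(O)O
Why: Proposed new method: fluoride removes the silyl group of 14 and triflate leaves to give aryne 17, whose strained triple bond adds across the C=O bond of DMF (formal [2+2] addition, then opening of the benzoxete) to give the phenoxide–iminium/aminomethylene dienone 18, the phenoxide oxygen of 18 binds the boron of 16 and the ate complex hands the 2-methylprop-1-enyl group to the iminium carbon (Petasis borono-Mannich step) to give 19, and at 90 °C 19 loses dimethylamine to the vinyl ortho-quinone methide 20, which cyclises. The closest known reaction types are the three-component coupling of arynes and DMF with carbon nucleophiles, the aryne/enal annulation to 2H-chromenes, and the secondary-amine-catalysed condensation of salicylaldehydes with alkenylboronic acids to 2H-chromenes, which runs through the same kind of phenoxide–iminium species as 18; what is new is their merger, so that DMF delivers O1 and C4 and the boronic acid delivers C3 and C2. The pyran ring closes by thermal oxa-6π electrocyclisation of the (Z)-dienone 20 (O1–C2 bond), after O1–C8a, C4a–C4 and C4–C3 have been formed in the same flask. No stereocentre remains, since the aminomethine centre of 19 is racemic and is erased by the elimination. The step needs regioselective insertion (oxygen at the future C8a, carbon at the future C4a) and chemoselective capture of the aryne by DMF: the methoxy group flanking the aryne polarises the triple bond so that the DMF oxygen attacks the distal and less hindered carbon, and DMF as solvent outcompetes the hindered diaryl ketone and the boronic acid. Adventitious hydrolysis of 18 is not fatal, because the resulting salicylaldehyde and the freed dimethylamine can re-form 18.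

**Step 7**
Reactants: 21 (5,7-dimethoxy-2,2-dimethyl-2H-chromen-6-yl)(phenyl)methanone
Product: 23 (5,7-dihydroxy-2,2-dimethyl-2H-chromen-6-yl)(phenyl)methanone, via monomethyl ether 22 (not isolated)
Conditions: BCl3 (excess), CH2Cl2, −78 to 0 °C; then H2O
Reagents that add atoms: none
Why: Lewis-acid ether cleavage assisted by chelation of boron between the ketone oxygen and each ortho-methoxy oxygen should remove first the more hindered C5 methyl (22) and then the C7 methyl, at temperatures low enough for the acid-labile 2H-pyran to survive.

**Step 8**
Reactants: 23 (5,7-dihydroxy-2,2-dimethyl-2H-chromen-6-yl)(phenyl)methanone; 24 1-bromo-3-methylbut-2-ene (prenyl bromide)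
Product: 26 6-benzoyl-7-hydroxy-2,2-dimethyl-8,8-bis(3-methylbut-2-en-1-yl)-2H-chromen-5(8H)-one (CNP0138894.0), via monoprenyl chromene 25 (not isolated)
Conditions: prenyl bromide (2.2 equiv), 10% aq. KOH, 0 °C; then dilute HCl
Reagents that add atoms: 1-bromo-3-methylbut-2-ene (24), CC(C)=CCBr
Why: Base-mediated C-alkylation of the acylphloroglucinol dianion (the known gem-diallylation type of acylphloroglucinols, SN2 at the primary allylic bromide) should go twice at C8, the only unsubstituted ring carbon, the second alkylation dearomatising the ring to the stabilised β-triketone enolate, with water favouring C- over O-alkylation and no stereocentre formed.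

**Compound list**
1 | 3,5-dimethoxyphenol | COc1cc(O)cc(OC)c1 | starting material
2 | N-bromosuccinimide | O=C1CCC(=O)N1Br | starting material
3 | 2-bromo-3,5-dimethoxyphenol | COc1cc(O)c(Br)c(OC)c1 | intermediate
4 | hexamethyldisilazane | C[Si](C)(C)N[Si](C)(C)C | starting material
5 | triisopropylsilyl trifluoromethanesulfonate | CC(C)[Si](OS(=O)(=O)C(F)(F)F)(C(C)C)C(C)C | starting material
6 | (2-bromo-3,5-dimethoxyphenoxy)trimethylsilane | COc1cc(O[Si](C)(C)C)c(Br)c(OC)c1 | intermediate
7 | lithium 3,5-dimethoxy-2-(trimethylsilyl)phenolate | COc1cc([O-])c([Si](C)(C)C)c(OC)c1.[Li+] | intermediate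
8 | [3,5-dimethoxy-2-(trimethylsilyl)phenoxy]triisopropylsilane | COc1cc(O[Si](C(C)C)(C(C)C)C(C)C)c([Si](C)(C)C)c(OC)c1 | intermediate
9 | N-methoxy-N-methylbenzamide | CON(C)C(=O)c1ccccc1 | starting material
10 | [2,6-dimethoxy-4-(triisopropylsilyloxy)-3-(trimethylsilyl)phenyl]lithium | [Li]c1c(OC)cc(O[Si](C(C)C)(C(C)C)C(C)C)c([Si](C)(C)C)c1OC | intermediate
11 | [2,6-dimethoxy-4-(triisopropylsilyloxy)-3-(trimethylsilyl)phenyl](phenyl)methanone | COc1cc(O[Si](C(C)C)(C(C)C)C(C)C)c([Si](C)(C)C)c(OC)c1C(=O)c1ccccc1 | intermediate
12 | [4-hydroxy-2,6-dimethoxy-3-(trimethylsilyl)phenyl](phenyl)methanone | COc1cc(O)c([Si](C)(C)C)c(OC)c1C(=O)c1ccccc1 | intermediate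
13 | trifluoromethanesulfonic anhydride | O=S(=O)(OS(=O)(=O)C(F)(F)F)C(F)(F)F | starting material
14 | 4-benzoyl-3,5-dimethoxy-2-(trimethylsilyl)phenyl trifluoromethanesulfonate | COc1cc(OS(=O)(=O)C(F)(F)F)c([Si](C)(C)C)c(OC)c1C(=O)c1ccccc1 | intermediate
15 | N,N-dimethylformamide | CN(C)C=O | starting material
16 | (2-methylprop-1-en-1-yl)boronic acid | CC(C)=CB(O)O | starting material
17 | 4-benzoyl-3,5-dimethoxy-1,2-didehydrobenzene (aryne) | COC1=CC#CC(OC)=C1C(=O)c1ccccc1 | intermediate
18 | 4-benzoyl-6-[(dimethylamino)methylidene]-3,5-dimethoxycyclohexa-2,4-dien-1-one | CN(C)C=C1C(=O)C=C(OC)C(C(=O)c2ccccc2)=C1OC | intermediate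
19 | [3-[1-(dimethylamino)-3-methylbut-2-en-1-yl]-4-hydroxy-2,6-dimethoxyphenyl](phenyl)methanone (racemic) | CN(C)C(C=C(C)C)c1c(O)cc(OC)c(C(=O)c2ccccc2)c1OC | intermediate
20 | (6Z)-4-benzoyl-3,5-dimethoxy-6-(3-methylbut-2-en-1-ylidene)cyclohexa-2,4-dien-1-one | CC(C)=C/C=C1\C(=O)C=C(OC)C(C(=O)c2ccccc2)=C1OC | intermediate
21 | (5,7-dimethoxy-2,2-dimethyl-2H-chromen-6-yl)(phenyl)methanone | COc1cc2OC(C)(C)C=Cc2c(OC)c1C(=O)c1ccccc1 | intermediate
22 | (5-hydroxy-7-methoxy-2,2-dimethyl-2H-chromen-6-yl)(phenyl)methanone | COc1cc2OC(C)(C)C=Cc2c(O)c1C(=O)c1ccccc1 | intermediate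
23 | (5,7-dihydroxy-2,2-dimethyl-2H-chromen-6-yl)(phenyl)methanone | Oc1cc2OC(C)(C)C=Cc2c(O)c1C(=O)c1ccccc1 | intermediate
24 | 1-bromo-3-methylbut-2-ene | CC(C)=CCBr | starting material
25 | [5,7-dihydroxy-2,2-dimethyl-8-(3-methylbut-2-en-1-yl)-2H-chromen-6-yl](phenyl)methanone | CC(C)=CCc1c(O)c(C(=O)c2ccccc2)c(O)c2C=CC(C)(C)Oc12 | intermediate
26 | 6-benzoyl-7-hydroxy-2,2-dimethyl-8,8-bis(3-methylbut-2-en-1-yl)-2H-chromen-5(8H)-one | CC(C)=CCC1(CC=C(C)C)C(O)=C(C(=O)c2ccccc2)C(=O)C2=C1OC(C)(C)C=C2 | target

Total step count: 8. Longest linear sequence: 8 steps.

**Steps most likely to fail**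

1. Step 6 (proposed new method). The alkenyl transfer from boron may be outrun by capture of 18 by a second aryne, fluoride may tie up the boronic acid, or the amine elimination and electrocyclisation may stall. The fallback uses known chemistry and sets out from 14. The aryne is generated with CsF in DMF and the DMF insertion adduct is hydrolysed with water to 3-benzoyl-6-hydroxy-2,4-dimethoxybenzaldehyde F1 (the known aryne–formamide insertion/hydrolysis route to salicylaldehydes). Isolated F1 is then condensed with 16 and catalytic dibenzylamine in dioxane at 90 °C (the known amine-catalysed Petasis-type route from salicylaldehydes and alkenylboronic acids to 2H-chromenes). The route is rejoined at 21.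

2. Step 8. O-alkylation may compete with C-alkylation, the second alkylation may stop short, or it may go to the benzoyl-bearing carbon. The fallback sets out from 23 and separates the two events. One equivalent of prenyl bromide in aqueous KOH should give isolated 25. The dearomatising second prenylation is then run under neutral conditions with a π-prenyl electrophile: Pd(PPh3)4 (zerovalent palladium), tert-butyl 3-methylbut-2-en-1-yl carbonate (CC(C)=CCOC(=O)OC(C)(C)C), THF, rt, a Tsuji–Trost-type dearomative allylation in which the soft carbon nucleophile attacks the unsubstituted allyl terminus. The route is rejoined at 26; no compound outside the list is made (F0).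

3. Step 7. The Lewis acid may ionise the tertiary allylic O1–C2 bond and open the pyran, HCl may add to the C3=C4 bond, or cleavage may stop after one methyl group. The fallback sets out from 21 and replaces the second Lewis-acid cleavage by nucleophilic dealkylation. One equivalent of BCl3 at −78 °C should give only the chelation-assisted first cleavage to isolated 22. The remaining methyl group is then removed by SN2 attack of NaSEt in DMF at 120 °C, conditions under which the base-stable chromene should survive, followed by dilute HCl. The route is rejoined at 23; no compound outside the list is made (F0).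

**Further compounds**
F1 | step 6 | 3-benzoyl-6-hydroxy-2,4-dimethoxybenzaldehyde | O=Cc1c(O)cc(OC)c(C(=O)c2ccccc2)c1OC
F0 | step 8 | none | none
F0 | step 7 | none | none
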